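Atoms are numbered along the chain from C1 (CH2OH of the side chain on the ether carbon C6) to C16 (the other CH2OH). Everything rests on cutting C10–C11: the carbinol C10 and the fully substituted C11, which carries the ether oxygen and the lactone carbonyl, are an aldol unit within the three-carbon bridge C8–C10 laid across the 1,4-dioxan-2-one ring. In one operation a cobalt hydride adds to C12 of a 3-alkylidene dioxanone and the C11 enolate captures the C10 aldehyde tethered to C7, which closes the oxepane and the seven-membered lactone and sets C10 and C11. Precursor 21 is that dioxanone aldehyde, made from nerol with C6 and C7 already in place.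

Key step: step 13

Remark: the configurations used are C6 S, C7 R, C10 S, C11 R, as read from the target SMILES; L-(+)-diethyl tartrate is taken to give the (2S,3S)-epoxy alcohol 4, as with other (E)-2-methylalk-2-en-1-ols; the C11=C12 geometry of 20 and 21 is left open because both isomers give the same enolate.

Step 1
Reactants: 1 nerol
Product: 2 tert-butyl{[(2Z)-3,7-dimethylocta-2,6-dien-1-yl]oxy}dimethylsilane
Conditions: TBSCl (1.1 equiv), imidazole (2 equiv), CH2Cl2, 0 °C to rt
Reagents that add atoms: tert-butyldimethylsilyl chloride, CC(C)(C)[Si](C)(C)Cl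
Why: Imidazole-promoted silyl ether formation at the only hydroxyl; no stereocentre is involved and the (Z)-alkene is untouched.

Step 2
Reactants: 2 neryl TBS ether
Product: 3 (2E,6Z)-8-[(tert-butyldimethylsilyl)oxy]-2,6-dimethylocta-2,6-dien-1-ol
Conditions: SeO2 (0.3 equiv), t-BuOOH (3 equiv), salicylic acid (0.1 equiv), CH2Cl2, 0 °C to rt
Reagents that add atoms: selenium dioxide, O=[Se]=O (delivers the oxygen); tert-butyl hydroperoxide, CC(C)(C)OO (terminal oxidant)
Why: Riley allylic oxidation (ene reaction, then [2,3]-sigmatropic shift) should attack the more electron-rich distal alkene, the C2=C3 alkene being deactivated by its allylic silyloxy group, and hydroxylate the methyl trans to the chain, which gives the (E)-allylic alcohol carrying C8.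

Step 3
Reactants: 3 (E)-allylic alcohol
Product: 4 [(2S,3S)-3-{(3Z)-5-[(tert-butyldimethylsilyl)oxy]-3-methylpent-3-en-1-yl}-2-methyloxiran-2-yl]methanol
Conditions: Ti(OiPr)4 (10 mol%), L-(+)-diethyl tartrate (12 mol%), t-BuOOH (2 equiv, decane), 4 Å MS, CH2Cl2, −20 °C
Reagents that add atoms: tert-butyl hydroperoxide, CC(C)(C)OO
Why: Sharpless asymmetric epoxidation: only the alkene of the free allylic alcohol is bound to titanium, and the L-(+)-tartrate complex adds oxygen to the face that gives the (2S,3S)-epoxide, which sets C6 (S) and C7 (S).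

Step 4
Reactants: 4 epoxy alcohol; 5 tert-butyl acetate
Product: 7 tert-butyl 3-[(2S,3S)-3-{(3Z)-5-[(tert-butyldimethylsilyl)oxy]-3-methylpent-3-en-1-yl}-2-methyloxiran-2-yl]propanoate, via triflate 6 (not isolated)
Conditions: Tf2O (1.1 equiv), 2,6-lutidine (1.5 equiv), CH2Cl2, −78 °C; then cannulated into LiCH2CO2tBu (from 5 and LDA, 2.5 equiv), THF–DMPU, −78 to −40 °C
Reagents that add atoms: none
Why: Triflation of the primary alcohol, then SN2 alkylation of the lithium ester enolate at the primary carbon; the trisubstituted epoxide is hindered at both carbons and should survive at low temperature, so C6 and C7 are unchanged while C9 and C10 are added.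

Step 5
Reactants: 7 epoxy ester
Product: 8 (5R)-5-[(1S,4Z)-6-[(tert-butyldimethylsilyl)oxy]-1-hydroxy-4-methylhex-4-en-1-yl]-5-methyloxolan-2-one
Conditions: CSA (0.1 equiv), CH2Cl2, 0 °C to rt
Reagents that add atoms: none
Why: Acid-catalysed 5-exo-tet opening of the epoxide by the ester carbonyl oxygen at the tertiary carbon C7 with inversion (anchimerically assisted lactonisation, tert-butyl leaving as isobutene) turns C7 into R, leaves C6 (S) and its oxygen untouched, and frees the C6 hydroxyl while O7 stays masked in the lactone.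

Step 6
Reactants: 9 triethyl phosphonoacetate
Product: 11 ethyl 2-diazo-2-(diethoxyphosphoryl)acetate, via sodium salt 10 (not isolated)
Conditions: NaH (1.1 equiv), THF, 0 °C; then TsN3 (1.05 equiv), 0 °C to rt
Reagents that add atoms: 4-methylbenzenesulfonyl azide, Cc1ccc(cc1)S(=O)(=O)N=[N+]=[N-]
Why: Regitz diazo transfer from the sulfonyl azide to the stabilised phosphonoacetate carbanion.

Step 7
Reactants: 8 hydroxy lactone; 11 diazophosphonoacetate
Product: 12 ethyl 2-(diethoxyphosphoryl)-2-{[(1S,4Z)-6-[(tert-butyldimethylsilyl)oxy]-4-methyl-1-[(2R)-2-methyl-5-oxooxolan-2-yl]hex-4-en-1-yl]oxy}acetate (both epimers at the phosphonate carbon)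
Conditions: Rh2(OAc)4 (2 mol%), benzene, 80 °C, slow addition of 11 (1.3 equiv)
Reagents that add atoms: none
Why: Dirhodium-carbenoid O–H insertion (oxonium ylide, then 1,2-proton shift) into the only hydroxyl of 8, so O6 is etherified without competition from O7; the new centre forms as both epimers, which is immaterial because it becomes sp2 in step 11.

Step 8
Reactants: 12 lactone phosphonoacetate
Product: 15 diethyl [(5S,6R)-6-(3-hydroxypropyl)-6-methyl-5-{(3Z)-3-methyl-5-[(tert-butyldimethylsilyl)oxy]pent-3-en-1-yl}-2-oxo-1,4-dioxan-3-yl]phosphonate, via sodium enolate 13 (not isolated), via diol 14 (not isolated)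
Conditions: NaHMDS (1.05 equiv), THF, −78 °C; LiBH4 (3 equiv), 0 °C to rt; aq. NH4Cl; then PPTS (0.2 equiv), PhMe, 5 Å MS, 60 °C
Reagents that add atoms: none
Why: Enolate formation shields the phosphonoacetate ester from hydride, so LiBH4 should reduce only the γ-lactone to the C7/C10 diol, and mild acid then closes the six-membered lactone from the tertiary C7 hydroxyl onto the ethyl ester (Thorpe–Ingold-assisted lactonisation; the primary C10 hydroxyl could only form a nine-membered ring); C6 and C7 are not touched.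

Step 9
Reactants: 15 dioxanone phosphonate alcohol
Product: 16 diethyl [(5S,6R)-6-methyl-5-{(3Z)-3-methyl-5-[(tert-butyldimethylsilyl)oxy]pent-3-en-1-yl}-2-oxo-6-[3-(triethylsilyloxy)propyl]-1,4-dioxan-3-yl]phosphonate
Conditions: TESCl (1.2 equiv), imidazole (2.5 equiv), CH2Cl2, 0 °C
Reagents that add atoms: chlorotriethylsilane, CC[Si](Cl)(CC)CC
Why: Silylation of the primary alcohol, which would otherwise quench the phosphonate anion of step 11; triethylsilyl is chosen because step 12 can oxidise it off directly.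

Step 10
Reactants: 17 methyl 3,3-dimethoxypropanoate
Product: 18 3,3-dimethoxypropanal
Conditions: DIBAL-H (1.05 equiv), CH2Cl2, −78 °C; Rochelle salt; used at once as a dried solution
Reagents that add atoms: none
Why: DIBAL-H half-reduction of an ester at −78 °C, where the tetrahedral aluminium alkoxide persists until work-up; the aldehyde is not stored because it loses methanol easily.

Step 11
Reactants: 16 phosphonate; 18 3,3-dimethoxypropanal
Product: 20 (5S,6R)-3-(3,3-dimethoxypropylidene)-6-methyl-5-{(3Z)-3-methyl-5-[(tert-butyldimethylsilyl)oxy]pent-3-en-1-yl}-6-[3-(triethylsilyloxy)propyl]-1,4-dioxan-2-one (E/Z mixture), via lithiated phosphonate 19 (not isolated)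
Conditions: LiHMDS (1.05 equiv), THF, −78 °C; then 18 (1.5 equiv), −78 to 0 °C
Reagents that add atoms: none
Why: Horner–Wadsworth–Emmons olefination of the lithiated α-alkoxy phosphono lactone with an aliphatic aldehyde at low temperature; both alkene geometries are acceptable because step 13 erases this element.

Step 12
Reactants: 20 alkylidene dioxanone TES ether
Product: 21 (5S,6R)-3-(3,3-dimethoxypropylidene)-6-methyl-5-{(3Z)-3-methyl-5-[(tert-butyldimethylsilyl)oxy]pent-3-en-1-yl}-6-(3-oxopropyl)-1,4-dioxan-2-one (E/Z mixture)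
Conditions: (COCl)2 (4 equiv), DMSO (8 equiv), CH2Cl2, −78 to −30 °C; Et3N (12 equiv), −78 °C to rt
Reagents that add atoms: none
Why: Swern oxidation applied directly to the primary triethylsilyl ether (silyl transfer to the chlorosulfonium salt, then alkoxysulfonium ylide fragmentation), which should leave the bulkier allylic TBS ether, the acetal and the lactone untouched.

Step 13
Reactants: 21 dioxanone aldehyde
Product: 24 (1R,2S,5R,9S)-1-(3,3-dimethoxypropyl)-2-hydroxy-5-methyl-9-{(3Z)-3-methyl-5-[(tert-butyldimethylsilyl)oxy]pent-3-en-1-yl}-6,8-dioxabicyclo[3.2.2]nonan-7-one, via cobalt enolate 22 (not isolated), via phenylsilyl ether 23 (not isolated)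
Conditions: Co(dpm)2 [bis(2,2,6,6-tetramethylheptane-3,5-dionato)cobalt, divalent cobalt] (10 mol%), PhSiH3 (1.5 equiv), ClCH2CH2Cl, degassed, 25 °C; then PPTS (cat.), MeOH, 0 °C
Reagents that add atoms: none
Why: The cobalt hydride formed from Co(dpm)2 and PhSiH3 transfers hydrogen to C12 of the captodative α-alkoxy acrylate and gives the O-bound cobalt enolate 22 without base, so the enolisable C10 aldehyde is not deprotonated; the enolate adds to the tethered aldehyde and the aldolate passes to silicon as 23, which turns the catalyst over. The closest known reaction type is the cobalt-catalysed reductive aldol cyclisation of aldehyde-tethered α,β-unsaturated carbonyl compounds. The single new bond C10–C11 closes the oxepane by a 7-enolexo-exo-trig attack and the seven-membered lactone by a 7-enolendo-exo-trig attack, both allowed. C11 is planar in the enolate and is then fixed by C7, because the three-carbon tether can only reach the enolate face cis to itself, so the C11=C12 geometry does not matter; C10 is set by a closed six-membered transition state in which cobalt bridges the enolate oxygen and the aldehyde oxygen, which places the new hydroxyl syn to the lactone carbonyl. The step needs hydride delivery to the conjugated alkene in the presence of the aldehyde and the isolated C2=C3 alkene, which conjugation with the lactone carbonyl and the neutral, oxygen-free conditions should secure.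

Step 14
Reactants: 24 bicyclic hydroxy lactone
Product: 27 3-[(1R,2S,5R,9S)-5-methyl-9-{(3Z)-3-methyl-5-[(tert-butyldimethylsilyl)oxy]pent-3-en-1-yl}-7-oxo-2-(triethylsilyloxy)-6,8-dioxabicyclo[3.2.2]nonan-1-yl]propanal, via triethylsilyl ether 25 (not isolated), via lutidinium salt 26 (not isolated)
Conditions: TESOTf (1.2 equiv), 2,6-lutidine (5 equiv), CH2Cl2, −78 °C; then TESOTf (2 equiv), 0 °C; then H2O, 0 °C to rt
Reagents that add atoms: triethylsilyl trifluoromethanesulfonate, CC[Si](CC)(CC)OS(=O)(=O)C(F)(F)F; water, O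
Why: Silyl triflate–lutidine silylation of the hindered C10 hydroxyl, then acetal cleavage by the same reagent pair through a lutidinium N,O-acetal salt that water hydrolyses, conditions that silyl ethers and the lactone tolerate; capping O10 first prevents a six-membered lactol with the C14 aldehyde and retro-aldol opening under the basic olefination that follows.

Step 15
Reactants: 27 aldehyde; 28 ethyl 2-[bis(2,2,2-trifluoroethoxy)phosphoryl]propanoate
Product: 29 ethyl (2Z)-2-methyl-5-[(1R,2S,5R,9S)-5-methyl-9-{(3Z)-3-methyl-5-[(tert-butyldimethylsilyl)oxy]pent-3-en-1-yl}-7-oxo-2-(triethylsilyloxy)-6,8-dioxabicyclo[3.2.2]nonan-1-yl]pent-2-enoate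
Conditions: 28 (1.5 equiv), KHMDS (1.4 equiv), 18-crown-6 (3 equiv), THF, −78 °C; then 27, −78 °C
Reagents that add atoms: none
Why: Still–Gennari olefination: the electron-poor bis(trifluoroethyl) phosphonate makes elimination from the kinetic adduct fast, which should give the (Z)-trisubstituted enoate with the ester cis to the chain; the lactone cannot enolise (C11 is quaternary) and O10 is silylated.

Step 16
Reactants: 29 (Z)-enoate
Product: 30 (1R,2S,5R,9S)-1-[(3Z)-5-hydroxy-4-methylpent-3-en-1-yl]-5-methyl-9-{(3Z)-3-methyl-5-[(tert-butyldimethylsilyl)oxy]pent-3-en-1-yl}-2-(triethylsilyloxy)-6,8-dioxabicyclo[3.2.2]nonan-7-one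
Conditions: DIBAL-H (2.3 equiv), CH2Cl2, −78 °C; Rochelle salt
Reagents that add atoms: none
Why: DIBAL-H 1,2-reduction of the ester to the allylic alcohol with retention of the Z geometry; the ethyl enoate should react before the lactone carbonyl, which lies between the quaternary C11 and the tertiary C7–O and is screened by the neighbouring C10 silyloxy group.

Step 17
Reactants: 30 bis-silyl ether
Product: 31 (1R,2S,5R,9S)-2-hydroxy-1-[(3Z)-5-hydroxy-4-methylpent-3-en-1-yl]-9-[(3Z)-5-hydroxy-3-methylpent-3-en-1-yl]-5-methyl-6,8-dioxabicyclo[3.2.2]nonan-7-one (CNP0105745.1)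
Conditions: HF·pyridine, pyridine, THF, 0 °C to rt
Reagents that add atoms: none
Why: Acidic fluoride desilylation should remove both silyl ethers in one operation and avoids the basic conditions that could trigger retro-aldol opening of the β-hydroxy lactone.

Compound list
1 | nerol | CC(C)=CCC/C(C)=C\CO | starting material
2 | neryl TBS ether | CC(C)=CCC/C(C)=C\CO[Si](C)(C)C(C)(C)C | intermediate
3 | (2E,6Z)-8-(TBS-oxy)-2,6-dimethylocta-2,6-dien-1-ol | OC/C(C)=C/CC/C(C)=C\CO[Si](C)(C)C(C)(C)C | intermediate
4 | (2S,3S)-epoxy alcohol | OC[C@]1(C)O[C@H]1CC/C(C)=C\CO[Si](C)(C)C(C)(C)C | intermediate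
5 | tert-butyl acetate | CC(=O)OC(C)(C)C | starting material
6 | (2S,3S)-epoxy triflate (not isolated) | FC(F)(F)S(=O)(=O)OC[C@]1(C)O[C@H]1CC/C(C)=C\CO[Si](C)(C)C(C)(C)C | intermediate
7 | (2S,3S)-epoxy tert-butyl ester | CC(C)(C)OC(=O)CC[C@]1(C)O[C@H]1CC/C(C)=C\CO[Si](C)(C)C(C)(C)C | intermediate
8 | (5R)-5-[(1S)-1-hydroxyalkyl]-5-methyl γ-lactone | C[C@@]1(CCC(=O)O1)[C@@H](O)CC/C(C)=C\CO[Si](C)(C)C(C)(C)C | intermediate
9 | triethyl phosphonoacetate | CCOC(=O)CP(=O)(OCC)OCC | starting material
10 | sodium salt of 9 (not isolated) | [Na+].CCOC(=O)[CH-]P(=O)(OCC)OCC | intermediate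
11 | ethyl 2-diazo-2-(diethoxyphosphoryl)acetate | CCOC(=O)C(=[N+]=[N-])P(=O)(OCC)OCC | intermediate
12 | O6-phosphonoacetate of lactone 8 | CCOC(=O)C(O[C@@H](CC/C(C)=C\CO[Si](C)(C)C(C)(C)C)[C@@]1(C)CCC(=O)O1)P(=O)(OCC)OCC | intermediate
13 | sodium enolate of 12 (not isolated) | [Na+].CCOC([O-])=C(O[C@@H](CC/C(C)=C\CO[Si](C)(C)C(C)(C)C)[C@@]1(C)CCC(=O)O1)P(=O)(OCC)OCC | intermediate
14 | (6S,7R)-7,10-diol phosphonoacetate (not isolated) | CCOC(=O)C(O[C@@H](CC/C(C)=C\CO[Si](C)(C)C(C)(C)C)[C@](C)(O)CCCO)P(=O)(OCC)OCC | intermediate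
15 | (5S,6R)-3-phosphono-1,4-dioxan-2-one, C10 alcohol | CCOP(=O)(OCC)C1O[C@@H](CC/C(C)=C\CO[Si](C)(C)C(C)(C)C)[C@@](C)(CCCO)OC1=O | intermediate
16 | (5S,6R)-3-phosphono-1,4-dioxan-2-one, C10 TES ether | CCOP(=O)(OCC)C1O[C@@H](CC/C(C)=C\CO[Si](C)(C)C(C)(C)C)[C@@](C)(CCCO[Si](CC)(CC)CC)OC1=O | intermediate
17 | methyl 3,3-dimethoxypropanoate | COC(OC)CC(=O)OC | starting material
18 | 3,3-dimethoxypropanal | COC(OC)CC=O | intermediate
19 | lithiated phosphonate of 16 (not isolated) | [Li+].CCOP(=O)(OCC)[C-]1O[C@@H](CC/C(C)=C\CO[Si](C)(C)C(C)(C)C)[C@@](C)(CCCO[Si](CC)(CC)CC)OC1=O | intermediate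
20 | (5S,6R)-3-alkylidene dioxanone, C10 TES ether | COC(OC)CC=C1O[C@@H](CC/C(C)=C\CO[Si](C)(C)C(C)(C)C)[C@@](C)(CCCO[Si](CC)(CC)CC)OC1=O | intermediate
21 | (5S,6R)-3-alkylidene dioxanone aldehyde (key-step precursor) | COC(OC)CC=C1O[C@@H](CC/C(C)=C\CO[Si](C)(C)C(C)(C)C)[C@@](C)(CCC=O)OC1=O | intermediate
22 | O-bound (dipivaloylmethanato)cobalt enolate of the reduced dioxanone (not isolated) | COC(OC)CCC1O[C@@H](CC/C(C)=C\CO[Si](C)(C)C(C)(C)C)[C@@](C)(CCC=O)OC=1O[Co]OC(=CC(=O)C(C)(C)C)C(C)(C)C | intermediate
23 | C10 phenylsilyl ether of 24 (not isolated) | COC(OC)CC[C@@]12O[C@@H](CC/C(C)=C\CO[Si](C)(C)C(C)(C)C)[C@@](C)(CC[C@@H]1O[SiH2]c1ccccc1)OC2=O | intermediate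
24 | (1R,2S,5R,9S)-bicyclic hydroxy lactone with C14 acetal | COC(OC)CC[C@@]12O[C@@H](CC/C(C)=C\CO[Si](C)(C)C(C)(C)C)[C@@](C)(CC[C@@H]1O)OC2=O | intermediate
25 | C10 TES ether of 24 (not isolated) | COC(OC)CC[C@@]12O[C@@H](CC/C(C)=C\CO[Si](C)(C)C(C)(C)C)[C@@](C)(CC[C@@H]1O[Si](CC)(CC)CC)OC2=O | intermediate
26 | C14 N-(1-methoxyalkyl)-2,6-lutidinium triflate (not isolated) | COC(CC[C@@]12O[C@@H](CC/C(C)=C\CO[Si](C)(C)C(C)(C)C)[C@@](C)(CC[C@@H]1O[Si](CC)(CC)CC)OC2=O)[n+]1c(C)cccc1C.[O-]S(=O)(=O)C(F)(F)F | intermediate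
27 | C14 aldehyde, C10 TES ether | O=CCC[C@@]12O[C@@H](CC/C(C)=C\CO[Si](C)(C)C(C)(C)C)[C@@](C)(CC[C@@H]1O[Si](CC)(CC)CC)OC2=O | intermediate
28 | ethyl 2-[bis(2,2,2-trifluoroethoxy)phosphoryl]propanoate | CCOC(=O)C(C)P(=O)(OCC(F)(F)F)OCC(F)(F)F | starting material
29 | (Z)-ethyl enoate | CCOC(=O)/C(C)=C\CC[C@@]12O[C@@H](CC/C(C)=C\CO[Si](C)(C)C(C)(C)C)[C@@](C)(CC[C@@H]1O[Si](CC)(CC)CC)OC2=O | intermediate
30 | (Z)-allylic alcohol, bis-silyl ether | OC/C(C)=C\CC[C@@]12O[C@@H](CC/C(C)=C\CO[Si](C)(C)C(C)(C)C)[C@@](C)(CC[C@@H]1O[Si](CC)(CC)CC)OC2=O | intermediate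
31 | CNP0105745.1 | C/C(=C/CC[C@@]12O[C@@H](CC/C(C)=C\CO)[C@@](C)(CC[C@@H]1O)OC2=O)CO | target

Total step count: 17 (including the preparation of reagents 11 and 18).
Longest linear sequence: 15 steps (1–5, 7–9, 11–17) from nerol.

Steps most likely to fail

Step 13. The hydride may reduce the aldehyde instead of the conjugated alkene, the enolate may be protonated or silylated before it cyclises, or the strained aldolate may revert.

Step 16. Hydride may also attack the lactone carbonyl, leading to a lactol or ring-opened diol. The fallback sets out from 27 and comes back at 30 without an ester. Stork–Zhao olefination with the ylide from (1-iodoethyl)triphenylphosphonium iodide and NaHMDS (THF, −78 °C) gives the (Z)-vinyl iodide F1. Stille coupling with (tributylstannyl)methanol (Pd(PPh3)4, dioxane, 80 °C) replaces iodine by CH2OH with retention and gives 30.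

Step 8. Incomplete masking of the ester as its enolate would allow over-reduction of the phosphonoacetate, and the tertiary alcohol may lactonise slowly. The fallback sets out from 8 and comes back at 14, with the lactone reduced before the phosphonoacetate exists. DIBAL-H (CH2Cl2, −78 °C) gives the lactol F2, and MeOH/PPTS gives the methyl acetal F3, in which the C6 hydroxyl is still the only OH. Rh2(OAc)4 and 11 give the phosphonoacetate F4. PPTS in acetone–water gives the lactol F5, and NaBH4 in EtOH at 0 °C, which spares the ethyl ester, gives diol 14, which is lactonised as in step 8.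

Further compounds
F1 | step 16 | (Z)-vinyl iodide | C/C(I)=C/CC[C@@]12O[C@@H](CC/C(C)=C\CO[Si](C)(C)C(C)(C)C)[C@@](C)(CC[C@@H]1O[Si](CC)(CC)CC)OC2=O
F2 | step 8 | (5R)-lactol of 8 | C[C@@]1(CCC(O)O1)[C@@H](O)CC/C(C)=C\CO[Si](C)(C)C(C)(C)C
F3 | step 8 | lactol methyl acetal with free C6 hydroxyl | C[C@@]1(CCC(OC)O1)[C@@H](O)CC/C(C)=C\CO[Si](C)(C)C(C)(C)C
F4 | step 8 | O6-phosphonoacetate of the methyl acetal | CCOC(=O)C(O[C@@H](CC/C(C)=C\CO[Si](C)(C)C(C)(C)C)[C@@]1(C)CCC(OC)O1)P(=O)(OCC)OCC
F5 | step 8 | O6-phosphonoacetate lactol | CCOC(=O)C(O[C@@H](CC/C(C)=C\CO[Si](C)(C)C(C)(C)C)[C@@]1(C)CCC(O)O1)P(=O)(OCC)OCC
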